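**Plan**

- Numbering: tetralone C1(=O), C2, C3(OH), C4, C4a, C5 (pyranone), C6 (3-methylbutyl), C7, C8(OH), C8a; ring A = benzene ring, ring B = ketone ring.
- Feature used: C8(OH)–C8a–C1(=O) is an enolised β-diketone and C7–C8(OH) a masked methyl ketone, so rings A and B are the Claisen/aldol product of an open chain in which C8a is the doubly activated carbon.
- Cuts: C1–C8a (Dieckmann), C6–C7 (aldol condensation), C4a–C5 (Michael). They give an alkynyl methyl ketone ester (C7, C8, C8a, C4a, C4 to C1) and a pyranyl ketone (C5, C6, side chain, protected pyranone).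
- Forward: one pot joins the two by Michael addition, closes ring B at C1–C8a, then ring A at C6–C7 with aromatisation. The second pyranone is carried intact from triacetic acid lactone.
- Stereochemistry: C3 (R) comes from alkaloid-catalysed desymmetrising methanolysis of prochiral 3-silyloxyglutaric anhydride. C4a is an alkyne carbon and never a carbonyl, so C1 and C4a cannot become equivalent and C3 is not scrambled.
- Endgame: one mild acidic unmasking of the silyl ether and the pyranone MOM ether.

Key step: step 8

Remark: the quinine-derived catalyst of step 1 is assumed to give the (R) half-ester; its quinidine-derived pseudoenantiomer would be used if the sense is opposite.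

**Route**

Step 1
Reactants: 1 3-[(tert-butyldimethylsilyl)oxy]glutaric anhydride
Product: 2 (3R)-3-[(tert-butyldimethylsilyl)oxy]-5-methoxy-5-oxopentanoic acid
Conditions: MeOH (10 equiv), (DHQ)2AQN (20 mol%), Et2O, −40 °C
Reagents that add atoms: methanol CO
Why: Alkaloid-catalysed desymmetrising alcoholysis of a prochiral cyclic anhydride, in which the chiral amine delivers methanol to one of the two enantiotopic carbonyl groups and so sets C3 as (R).

Step 2
Reactants: 2 (3R)-3-[(tert-butyldimethylsilyl)oxy]-5-methoxy-5-oxopentanoic acid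
Product: 3 methyl (3R)-3-[(tert-butyldimethylsilyl)oxy]-5-hydroxypentanoate
Conditions: BH3·SMe2 (1.2 equiv), THF, 0 °C → rt; then aqueous work-up
Reagents that add atoms: none
Why: Chemoselective borane reduction of a carboxylic acid beside a methyl ester through the acyloxyborane, which should leave the silyl ether and C3 untouched.

Step 3
Reactants: 3 methyl (3R)-3-[(tert-butyldimethylsilyl)oxy]-5-hydroxypentanoate
Product: 4 methyl (3R)-3-[(tert-butyldimethylsilyl)oxy]-5-oxopentanoate
Conditions: TEMPO (10 mol%), PhI(OAc)2 (1.1 equiv), CH2Cl2, rt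
Reagents that add atoms: none
Why: Oxoammonium-catalysed oxidation of the primary alcohol to the aldehyde under near-neutral conditions, which should avoid β-elimination of the silyloxy group.

Step 4
Reactants: 4 methyl (3R)-3-[(tert-butyldimethylsilyl)oxy]-5-oxopentanoate
Product: 5 methyl (3R)-3-[(tert-butyldimethylsilyl)oxy]hex-5-ynoate
Conditions: dimethyl (1-diazo-2-oxopropyl)phosphonate (1.3 equiv), K2CO3 (2 equiv), MeOH, 0 °C → rt
Reagents that add atoms: dimethyl (1-diazo-2-oxopropyl)phosphonate CC(=O)C(=[N+]=[N-])P(=O)(OC)OC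
Why: Seyferth–Gilbert homologation with the Ohira–Bestmann reagent turns the aldehyde carbon into the internal alkyne carbon (future C4a) and adds the terminal one (future C8a); methanol as solvent keeps the methyl ester unchanged.

Step 5
Reactants: 5 methyl (3R)-3-[(tert-butyldimethylsilyl)oxy]hex-5-ynoate
Product: 6 methyl (3R)-3-[(tert-butyldimethylsilyl)oxy]-7-oxooct-5-ynoate
Conditions: acetyl chloride (1.5 equiv), PdCl2(PPh3)2 (2 mol%), CuI (4 mol%), Et3N (2 equiv), THF, rt
Reagents that add atoms: acetyl chloride CC(Cl)=O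
Why: Acyl Sonogashira coupling of the terminal alkyne with an acid chloride gives the alkynyl methyl ketone without an organolithium, so the ester survives.

Step 6
Reactants: 7 4-hydroxy-6-methyl-2H-pyran-2-one (triacetic acid lactone)
Product: 8 4-(methoxymethoxy)-6-methyl-2H-pyran-2-one
Conditions: MOMCl (1.2 equiv), iPr2NEt (1.5 equiv), CH2Cl2, 0 °C → rt
Reagents that add atoms: chloromethyl methyl ether COCCl
Why: O-Alkylation of the vinylogous acid masks the pyranone hydroxyl and removes the nucleophilicity of the pyranone C3 position, which would otherwise compete in step 8.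

Step 7
Reactants: 8 4-(methoxymethoxy)-6-methyl-2H-pyran-2-one; 9 methyl 4-methylpentanoate
Product: 10 4-(methoxymethoxy)-6-(5-methyl-2-oxohexyl)-2H-pyran-2-one
Conditions: LiN(iPr)2 (2.1 equiv), THF, −78 °C; then 9, −78 → 0 °C; 1 M HCl quench
Reagents that add atoms: none
Why: Lateral (vinylogous) deprotonation of the 6-methyl group followed by Claisen-type acylation with the ester, the second equivalent of base being taken up by the more acidic product.

Step 8
Reactants: 6 methyl (3R)-3-[(tert-butyldimethylsilyl)oxy]-7-oxooct-5-ynoate; 10 4-(methoxymethoxy)-6-(5-methyl-2-oxohexyl)-2H-pyran-2-one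
Product: 13 (3R)-3-[(tert-butyldimethylsilyl)oxy]-8-hydroxy-5-[4-(methoxymethoxy)-2-oxo-2H-pyran-6-yl]-6-(3-methylbutyl)-3,4-dihydronaphthalen-1(2H)-one, via enedione Michael adduct 11 (not isolated), via ring B triketone 12 (not isolated)
Conditions: 10 (1.05 equiv), NaH (1.0 equiv), THF, 0 °C; add 6, 0 °C → rt; then 50 °C; AcOH quench
Reagents that add atoms: none
Why: Proposed new method: the sodium enolate of 10 adds through C5 to the ynone β-carbon C4a (Michael) and proton transfer gives the C5–C4a–C8a–C8 dienolate, whose α-carbon C8a attacks the C1 ester (Dieckmann, 6-exo-trig, ring B), in the manner of the known Claisen-type closure of 7-oxoalkanoates to 2-acylcyclohexanones. The methanol set free then shuttles protons so that the C7 enolate of the acetyl group condenses with the C6 ketone (6-exo-trig aldol, loss of water) and the dienone tautomerises to the C8 phenol (ring A), the closest known reaction type being the Robinson-type Michael/aldol benzannulation of alkynyl methyl ketones with active-methylene ketones. No lasting stereocentre is formed: C3 is a silyl ether that is not α to any carbonyl and stays (R), the C5 epimers of 11 and 12 vanish on aromatisation, and C4a is never a carbonyl, so no symmetrical 2-acylcyclohexane-1,3-dione can arise. The step needs ring B to close before ring A, because a phenoxide would no longer be C-acylated by the ester; with one equivalent of base in an aprotic medium the C5-centred anion holds the C6 and C8 carbonyls as enolates, so no aldol should run until the Dieckmann has released methanol. Acylation at C8a and not at C5 is secured because only the C8a product is an enolisable tricarbonyl while the quaternary C5 product can revert by retro-Claisen, and the aldol sense is secured because C7 and C6 are held cis on the C4a=C8a bond of ring B.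

Step 9
Reactants: 13 (3R)-3-[(tert-butyldimethylsilyl)oxy]-8-hydroxy-5-[4-(methoxymethoxy)-2-oxo-2H-pyran-6-yl]-6-(3-methylbutyl)-3,4-dihydronaphthalen-1(2H)-one
Product: 14 (3R)-3,8-dihydroxy-5-(4-hydroxy-2-oxo-2H-pyran-6-yl)-6-(3-methylbutyl)-3,4-dihydronaphthalen-1(2H)-one
Conditions: aq. HF (48%), MeCN, 0 °C → rt
Reagents that add atoms: none
Why: Acidic desilylation of the secondary TBS ether and hydrolysis of the pyranone MOM acetal (an acetal of a vinylogous acid) in one operation; cold dilute acid should spare the β-hydroxy ketone from dehydration to the naphthol.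

**Compound list**

1 | 3-[(tert-butyldimethylsilyl)oxy]glutaric anhydride | CC(C)(C)[Si](C)(C)OC1CC(=O)OC(=O)C1 | starting material
2 | (3R)-3-[(tert-butyldimethylsilyl)oxy]-5-methoxy-5-oxopentanoic acid | COC(=O)C[C@H](O[Si](C)(C)C(C)(C)C)CC(=O)O | intermediate
3 | methyl (3R)-3-[(tert-butyldimethylsilyl)oxy]-5-hydroxypentanoate | COC(=O)C[C@H](O[Si](C)(C)C(C)(C)C)CCO | intermediate
4 | methyl (3R)-3-[(tert-butyldimethylsilyl)oxy]-5-oxopentanoate | COC(=O)C[C@H](O[Si](C)(C)C(C)(C)C)CC=O | intermediate
5 | methyl (3R)-3-[(tert-butyldimethylsilyl)oxy]hex-5-ynoate | COC(=O)C[C@H](O[Si](C)(C)C(C)(C)C)CC#C | intermediate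
6 | methyl (3R)-3-[(tert-butyldimethylsilyl)oxy]-7-oxooct-5-ynoate | COC(=O)C[C@H](O[Si](C)(C)C(C)(C)C)CC#CC(C)=O | intermediate
7 | 4-hydroxy-6-methyl-2H-pyran-2-one (triacetic acid lactone) | Cc1cc(O)cc(=O)o1 | starting material
8 | 4-(methoxymethoxy)-6-methyl-2H-pyran-2-one | COCOc1cc(C)oc(=O)c1 | intermediate
9 | methyl 4-methylpentanoate | COC(=O)CCC(C)C | starting material
10 | 4-(methoxymethoxy)-6-(5-methyl-2-oxohexyl)-2H-pyran-2-one | CC(C)CCC(=O)Cc1cc(OCOC)cc(=O)o1 | intermediate
11 | methyl (3R)-3-[(tert-butyldimethylsilyl)oxy]-5-{1-[4-(methoxymethoxy)-2-oxo-2H-pyran-6-yl]-5-methyl-2-oxohexyl}-7-oxooct-5-enoate (alkene isomers, epimers at the side-chain methine) | COC(=O)C[C@H](O[Si](C)(C)C(C)(C)C)CC(=CC(C)=O)C(C(=O)CCC(C)C)c1cc(OCOC)cc(=O)o1 | intermediate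
12 | (5R)-2-acetyl-5-[(tert-butyldimethylsilyl)oxy]-3-{1-[4-(methoxymethoxy)-2-oxo-2H-pyran-6-yl]-5-methyl-2-oxohexyl}cyclohex-2-en-1-one (epimers at the side-chain methine, drawn as the triketone tautomer) | CC(=O)C1=C(C(C(=O)CCC(C)C)c2cc(OCOC)cc(=O)o2)C[C@@H](O[Si](C)(C)C(C)(C)C)CC1=O | intermediate
13 | (3R)-3-[(tert-butyldimethylsilyl)oxy]-8-hydroxy-5-[4-(methoxymethoxy)-2-oxo-2H-pyran-6-yl]-6-(3-methylbutyl)-3,4-dihydronaphthalen-1(2H)-one | CC(C)CCc1cc(O)c2c(c1-c1cc(OCOC)cc(=O)o1)C[C@@H](O[Si](C)(C)C(C)(C)C)CC2=O | intermediate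
14 | (3R)-3,8-dihydroxy-5-(4-hydroxy-2-oxo-2H-pyran-6-yl)-6-(3-methylbutyl)-3,4-dihydronaphthalen-1(2H)-one | CC(C)CCc1cc(O)c2c(c1-c1cc(O)cc(=O)o1)C[C@@H](O)CC2=O | target

**Step count**

Total steps: 9. Longest linear sequence: 7 (steps 1 to 5, 8, 9).

**Steps most likely to fail**

Step 8 (Proposed new method). Ring A may close before ring B, leaving a phenol whose phenoxide is not C-acylated by the ester. Acylation may also occur at C5, or the C3 silyloxy group may be lost by E1cB from a C4 or C2 carbanion with aromatisation of ring B. The fallback sets out from 6 and 10 and uses known chemistry in two stages. With Cs2CO3 in MeCN at rt to 50 °C the ynone Michael/aldol benzannulation alone should give methyl (3R)-3-[(tert-butyldimethylsilyl)oxy]-4-{5-hydroxy-2-[4-(methoxymethoxy)-2-oxo-2H-pyran-6-yl]-3-(3-methylbutyl)phenyl}butanoate F1. Hydrolysis with Me3SnOH in 1,2-dichloroethane at 70 °C should give (3R)-3-[(tert-butyldimethylsilyl)oxy]-4-{5-hydroxy-2-[4-(methoxymethoxy)-2-oxo-2H-pyran-6-yl]-3-(3-methylbutyl)phenyl}butanoic acid F2. Intramolecular Friedel–Crafts acylation through the mixed anhydride ((CF3CO)2O, CH2Cl2, 0 °C), ortho to the C8 hydroxyl, then closes C1–C8a and comes back to the route at 13.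

Step 9. Acid may dehydrate the β-hydroxy ketone with aromatisation of ring B, or the MOM acetal may be cleaved incompletely. The fallback sets out from 13 and unmasks the two groups separately without aqueous acid. MgBr2·OEt2 with EtSH in Et2O at 0 °C transfers the MOM group to the thiol and should give (3R)-3-[(tert-butyldimethylsilyl)oxy]-8-hydroxy-5-(4-hydroxy-2-oxo-2H-pyran-6-yl)-6-(3-methylbutyl)-3,4-dihydronaphthalen-1(2H)-one F3. Pyridine-buffered HF·pyridine in THF at 0 °C then removes the silyl group and comes back to the route at 14.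

Step 5. Acetyl chloride may form ketene with the amine, and the propargylic β-silyloxy ynone may isomerise or eliminate under the amine and the Pd/Cu catalysts. The fallback sets out from 5 and makes the C–C bond by carbonyl addition. Zn(OTf)2 and Et3N with acetaldehyde in toluene at rt (alkynylzinc addition, ester tolerated) should give methyl (3R)-3-[(tert-butyldimethylsilyl)oxy]-7-hydroxyoct-5-ynoate F4 as a mixture of carbinol epimers. Oxidation with MnO2 in CH2Cl2 comes back to the route at 6.

Further compounds
F1 | step 8 | methyl (3R)-3-[(tert-butyldimethylsilyl)oxy]-4-{5-hydroxy-2-[4-(methoxymethoxy)-2-oxo-2H-pyran-6-yl]-3-(3-methylbutyl)phenyl}butanoate | COC(=O)C[C@H](O[Si](C)(C)C(C)(C)C)Cc1cc(O)cc(CCC(C)C)c1-c1cc(OCOC)cc(=O)o1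
F2 | step 8 | (3R)-3-[(tert-butyldimethylsilyl)oxy]-4-{5-hydroxy-2-[4-(methoxymethoxy)-2-oxo-2H-pyran-6-yl]-3-(3-methylbutyl)phenyl}butanoic acid | OC(=O)C[C@H](O[Si](C)(C)C(C)(C)C)Cc1cc(O)cc(CCC(C)C)c1-c1cc(OCOC)cc(=O)o1
F3 | step 9 | (3R)-3-[(tert-butyldimethylsilyl)oxy]-8-hydroxy-5-(4-hydroxy-2-oxo-2H-pyran-6-yl)-6-(3-methylbutyl)-3,4-dihydronaphthalen-1(2H)-one | CC(C)CCc1cc(O)c2c(c1-c1cc(O)cc(=O)o1)C[C@@H](O[Si](C)(C)C(C)(C)C)CC2=O
F4 | step 5 | methyl (3R)-3-[(tert-butyldimethylsilyl)oxy]-7-hydroxyoct-5-ynoate (carbinol epimers) | COC(=O)C[C@H](O[Si](C)(C)C(C)(C)C)CC#CC(C)O
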